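The hydroxylated ε-ring (ring B) is cut back to a 2,4,4-trimethylcyclohex-2-enone whose six carbons C1′–C6′ come from isobutyraldehyde and a β-substituted ethyl enone. One amine-catalysed Michael–aldol annulation forms C1′–C2′ and C5′=C6′, closes the ring and sets C2′; it exploits the gem-dimethyl quaternary C1′ beside the C2′ stereocentre and the C5′ methyl. Because C2 of ring A has the same spatial configuration, the same enone serves both rings: vinyl cuprate addition gives the trans ring B, a suprafacial [2,3]-Wittig shift the cis ring A. The precursor is (E)-7-silyloxyhept-4-en-3-one. Two C20 phosphonium salts and a C10 dialdehyde build the polyene.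

Key step: step 2

Remark on the target: ring A is (2S,6R) with the C2 prenyl group and the C6 polyene cis; ring B is (2′R,6′S) with the C2′ arm and the C6′ polyene trans; C2 and C2′ have the same spatial arrangement (the descriptors differ only through the hydroxyl), so the (5S)-enone 6 serves both rings.
Remark on the precursor: the two-carbon arm is carried as a tert-butyldimethylsilyl ether (TBSO = tert-butyl(dimethyl)silyloxy) and not as an acetal, because an acetal beside the γ-carbon can ionise or lose alcohol once the amine forms a dienamine (a catalyst-consuming aminodienone) and would not survive the later acidic salt formation; carbon skeleton and bond-forming events are unchanged.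
Remark on the catalyst: the sense of induction of 9-amino-9-deoxy-epi-cinchona amines on this enone class is not established; the pseudo-enantiomer that leads to the (5S)-enone 6 is assigned by a test reaction.

Step 1
Reactants: 1 3-(TBSO)propanal; 2 diethyl (2-oxobutyl)phosphonate
Product: 3 (4E)-7-(TBSO)hept-4-en-3-one
Conditions: Ba(OH)2 (activated), THF–H2O (40:1), rt
Reagents that add atoms: none
Why: Horner–Wadsworth–Emmons olefination of an aldehyde with a β-ketophosphonate under mild hydroxide conditions should give the E-enone without β-elimination of the silyloxy group.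

Step 2
Reactants: 3 (4E)-7-(TBSO)hept-4-en-3-one; 4 isobutyraldehyde
Product: 6 (5S)-5-[2-(TBSO)ethyl]-2,4,4-trimethylcyclohex-2-en-1-one, via keto aldehyde 5 (not isolated)
Conditions: 9-amino-9-deoxy-epi-quinidine or 9-amino-9-deoxy-epi-quinine (20 mol %, whichever gives (5S)-6), 2-fluorobenzoic acid (40 mol %), 4 (4 equiv), toluene, 40 °C; then 70 °C, sealed tube
Reagents that add atoms: none
Why: Proposed new method: the primary amine is expected to condense with 3 to an α,β-unsaturated iminium ion and with 4 to an imine that tautomerises to the enamine, whose nucleophilic carbon adds to the iminium β-carbon (C1′–C2′), hydrolysis giving keto aldehyde 5; the amine then forms the more substituted enamine of the ethyl ketone, which attacks the neopentyl aldehyde, and loss of water gives C5′=C6′. The closest known reaction types are the amine-catalysed Robinson annulation of α-branched aldehydes with vinyl ketones to 4,4-disubstituted cyclohexenones and the primary-amine iminium catalysis of conjugate additions to β-alkyl enones; their combination on a β-substituted enone with an α,α-disubstituted aldehyde is the untested part. The ring closes by a 6-(enolendo)-exo-trig aldol condensation. The C2′ stereocentre is set in the Michael step by the catalyst, whose quinoline wall and quinuclidinium–carboxylate ion pair are expected to shield one face of the E-iminium ion so that the enamine attacks the Si face of C5 of 3. The step needs C–C bond formation at the β-carbon ahead of self-condensation and one aldol regiochemistry: 4 has a single α-hydrogen and cannot dehydrate after self-aldolisation, the silyl ether arm gives a dienamine nothing to eliminate, and only the ethyl CH2 can reach the aldehyde through a six-membered ring, the other α-carbon leading to a cyclobutane.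

Step 3
Reactants: 6 (5S)-5-[2-(TBSO)ethyl]-2,4,4-trimethylcyclohex-2-en-1-one
Product: 8 (3R,5S)-5-[2-(TBSO)ethyl]-3-ethenyl-2,4,4-trimethylcyclohex-1-en-1-yl trifluoromethanesulfonate, via bromomagnesium enolate 7 (not isolated)
Conditions: CH2=CHMgBr, CuBr·SMe2, THF–Me2S, −78 → −30 °C; then 2-[N,N-bis(trifluoromethylsulfonyl)amino]-5-chloropyridine, −78 °C → rt
Reagents that add atoms: vinylmagnesium bromide C=C[Mg]Br; 2-[N,N-bis(trifluoromethylsulfonyl)amino]-5-chloropyridine FC(F)(F)S(=O)(=O)N(c1ccc(Cl)cn1)S(=O)(=O)C(F)(F)F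
Why: Conjugate addition of a vinyl homocuprate to a cyclohexenone with O-sulfonylation of the regiodefined enolate is established chemistry, and the vinyl group should enter C6′ by axial attack on the half-chair that has the C2′ arm equatorial, away from the axial C1′ methyl and anti to the arm, which sets the trans relationship (later 6′S).

Step 4
Reactants: 8 (3R,5S)-5-[2-(TBSO)ethyl]-3-ethenyl-2,4,4-trimethylcyclohex-1-en-1-yl trifluoromethanesulfonate
Product: 9 tert-butyl{2-[(1R,5S)-5-ethenyl-4,6,6-trimethylcyclohex-3-en-1-yl]ethoxy}dimethylsilane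
Conditions: Pd(OAc)2 (5 mol %), PPh3 (10 mol %), HCO2H, n-Bu3N, DMF, 60 °C
Reagents that add atoms: none
Why: Palladium-catalysed formate reduction of an enol triflate replaces C–OTf by C–H without moving the double bond, giving the C4′=C5′ alkene of the ε-ring and leaving the allylic C6′ stereocentre untouched.

Step 5
Reactants: 9 tert-butyl{2-[(1R,5S)-5-ethenyl-4,6,6-trimethylcyclohex-3-en-1-yl]ethoxy}dimethylsilane; 10 but-3-en-2-one
Product: 11 (3E)-4-{(1S,5R)-5-[2-(TBSO)ethyl]-2,6,6-trimethylcyclohex-2-en-1-yl}but-3-en-2-one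
Conditions: second-generation Hoveyda–Grubbs catalyst (5 mol %), 1,4-benzoquinone (10 mol %), 10 (5 equiv), CH2Cl2, 40 °C
Reagents that add atoms: none
Why: Olefin cross-metathesis of a monosubstituted alkene with an electron-poor vinyl ketone should give the E-enone, the trisubstituted ring alkene being inert and benzoquinone suppressing double-bond migration.

Step 6
Reactants: 11 (3E)-4-{(1S,5R)-5-[2-(TBSO)ethyl]-2,6,6-trimethylcyclohex-2-en-1-yl}but-3-en-2-one
Product: 12 (1E)-1-{(1S,5R)-5-[2-(TBSO)ethyl]-2,6,6-trimethylcyclohex-2-en-1-yl}-3-methylpenta-1,4-dien-3-ol (both C3 epimers)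
Conditions: CH2=CHMgBr, THF, −78 → 0 °C; aq. NH4Cl
Reagents that add atoms: vinylmagnesium bromide C=C[Mg]Br
Why: Grignard 1,2-addition to the methyl ketone, as in the preparation of vinyl ionols, gives the tertiary bis-allylic alcohol, whose new carbinol centre forms unselectively and is erased in step 9.

Step 7
Reactants: 12 (1E)-1-{(1S,5R)-5-[2-(TBSO)ethyl]-2,6,6-trimethylcyclohex-2-en-1-yl}-3-methylpenta-1,4-dien-3-ol
Product: 13 (1E)-1-[(1S,5R)-5-(2-hydroxyethyl)-2,6,6-trimethylcyclohex-2-en-1-yl]-3-methylpenta-1,4-dien-3-ol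
Conditions: n-Bu4NF, THF, rt
Reagents that add atoms: none
Why: Fluoride-mediated desilylation frees the primary alcohol under conditions that leave the acid-sensitive tertiary alcohol alone.

Step 8
Reactants: 13 (1E)-1-[(1S,5R)-5-(2-hydroxyethyl)-2,6,6-trimethylcyclohex-2-en-1-yl]-3-methylpenta-1,4-dien-3-ol
Product: 15 ethyl (2E)-4-{(1R,5S)-5-[(1E)-3-hydroxy-3-methylpenta-1,4-dien-1-yl]-4,6,6-trimethylcyclohex-3-en-1-yl}-2-methylbut-2-enoate, via aldehyde 14 (not isolated)
Conditions: n-Pr4N[RuO4] (5 mol %), N-methylmorpholine N-oxide, 4 Å molecular sieves, CH2Cl2, rt; then Ph3P=C(CH3)CO2Et, rt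
Reagents that add atoms: ethyl 2-(triphenylphosphoranylidene)propanoate CCOC(=O)C(C)=P(c1ccccc1)(c1ccccc1)c1ccccc1
Why: Ley–Griffith oxidation touches only the primary alcohol under neutral conditions, and the stabilised Wittig ylide converts the aldehyde in the same flask into the E-configured trisubstituted enoate.

Step 9
Reactants: 15 ethyl (2E)-4-{(1R,5S)-5-[(1E)-3-hydroxy-3-methylpenta-1,4-dien-1-yl]-4,6,6-trimethylcyclohex-3-en-1-yl}-2-methylbut-2-enoate
Product: 16 [(2E,4E)-5-{(1S,5R)-5-[(2E)-4-ethoxy-3-methyl-4-oxobut-2-en-1-yl]-2,6,6-trimethylcyclohex-2-en-1-yl}-3-methylpenta-2,4-dien-1-yl]triphenylphosphonium bromide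
Conditions: PPh3·HBr, MeOH, 0 °C → rt; crystallisation
Reagents that add atoms: triphenylphosphine hydrobromide [Br-].[PH+](c1ccccc1)(c1ccccc1)c1ccccc1
Why: Ionisation of the tertiary bis-allylic alcohol gives a pentadienyl cation that PPh3 captures at its primary terminus (allylic transposition), the standard entry to C15-type carotenoid Wittig salts, so the carbinol centre disappears and the two chain double bonds are expected mainly E.

Step 10
Reactants: 6 (5S)-5-[2-(TBSO)ethyl]-2,4,4-trimethylcyclohex-2-en-1-one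
Product: 17 (1R,5S)-5-[2-(TBSO)ethyl]-2,4,4-trimethylcyclohex-2-en-1-ol (hydroxyl cis to the arm)
Conditions: NaBH4, CeCl3·7H2O, MeOH, −20 °C
Reagents that add atoms: none
Why: Luche 1,2-reduction should deliver hydride axially to the conformer with equatorial arm, giving the pseudo-equatorial alcohol cis to the arm, as carvone gives cis-carveol.

Step 11
Reactants: 17 (1R,5S)-5-[2-(TBSO)ethyl]-2,4,4-trimethylcyclohex-2-en-1-ol; 18 tributyl(iodomethyl)stannane
Product: 19 tributyl[({(1R,5S)-5-[2-(TBSO)ethyl]-2,4,4-trimethylcyclohex-2-en-1-yl}oxy)methyl]stannane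
Conditions: KH, THF, 0 °C; then 18, rt
Reagents that add atoms: none
Why: Williamson etherification of the potassium alkoxide with the primary iodide; no stereocentre is touched.

Step 12
Reactants: 19 tributyl[({(1R,5S)-5-[2-(TBSO)ethyl]-2,4,4-trimethylcyclohex-2-en-1-yl}oxy)methyl]stannane
Product: 21 {(1R,5R)-5-[2-(TBSO)ethyl]-2,6,6-trimethylcyclohex-2-en-1-yl}methanol, via lithiomethyl ether 20 (not isolated)
Conditions: n-BuLi, THF, −78 → −20 °C; aq. NH4Cl
Reagents that add atoms: none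
Why: Tin–lithium exchange gives the α-alkoxy organolithium, which undergoes the [2,3]-Wittig rearrangement (Still variant) suprafacially, so the C6–C7 bond forms on the ring face that carried oxygen, cis to the C2 arm (6R), while the double bond moves to C4=C5.

Step 13
Reactants: 21 {(1R,5R)-5-[2-(TBSO)ethyl]-2,6,6-trimethylcyclohex-2-en-1-yl}methanol
Product: 22 (1R,5R)-5-[2-(TBSO)ethyl]-2,6,6-trimethylcyclohex-2-ene-1-carbaldehyde
Conditions: n-Pr4N[RuO4] (5 mol %), N-methylmorpholine N-oxide, 4 Å molecular sieves, CH2Cl2, 0 °C → rt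
Reagents that add atoms: none
Why: Ley–Griffith oxidation under neutral conditions should give the aldehyde without epimerisation at C6 or migration of the ring double bond.

Step 14
Reactants: 22 (1R,5R)-5-[2-(TBSO)ethyl]-2,6,6-trimethylcyclohex-2-ene-1-carbaldehyde; 23 diethyl (2-oxopropyl)phosphonate
Product: 24 (3E)-4-{(1R,5R)-5-[2-(TBSO)ethyl]-2,6,6-trimethylcyclohex-2-en-1-yl}but-3-en-2-one
Conditions: Ba(OH)2 (activated), THF–H2O (40:1), 0 °C → rt
Reagents that add atoms: none
Why: Horner–Wadsworth–Emmons olefination with a β-ketophosphonate gives the E-enone, and the mild heterogeneous base should leave the hindered C6–H, flanked by the quaternary C1, in place.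

Step 15
Reactants: 24 (3E)-4-{(1R,5R)-5-[2-(TBSO)ethyl]-2,6,6-trimethylcyclohex-2-en-1-yl}but-3-en-2-one
Product: 25 (1E)-1-{(1R,5R)-5-[2-(TBSO)ethyl]-2,6,6-trimethylcyclohex-2-en-1-yl}-3-methylpenta-1,4-dien-3-ol (both C3 epimers)
Conditions: CH2=CHMgBr, THF, −78 → 0 °C; aq. NH4Cl
Reagents that add atoms: vinylmagnesium bromide C=C[Mg]Br
Why: Grignard 1,2-addition to the methyl ketone as in step 6, the new carbinol centre being unselective and erased in step 19.

Step 16
Reactants: 25 (1E)-1-{(1R,5R)-5-[2-(TBSO)ethyl]-2,6,6-trimethylcyclohex-2-en-1-yl}-3-methylpenta-1,4-dien-3-ol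
Product: 26 (1E)-1-[(1R,5R)-5-(2-hydroxyethyl)-2,6,6-trimethylcyclohex-2-en-1-yl]-3-methylpenta-1,4-dien-3-ol
Conditions: n-Bu4NF, THF, rt
Reagents that add atoms: none
Why: Fluoride-mediated desilylation of the primary silyl ether, as in step 7.

Step 17
Reactants: 26 (1E)-1-[(1R,5R)-5-(2-hydroxyethyl)-2,6,6-trimethylcyclohex-2-en-1-yl]-3-methylpenta-1,4-dien-3-ol
Product: 27 2-{(1R,5R)-5-[(1E)-3-hydroxy-3-methylpenta-1,4-dien-1-yl]-4,6,6-trimethylcyclohex-3-en-1-yl}acetaldehyde
Conditions: n-Pr4N[RuO4] (5 mol %), N-methylmorpholine N-oxide, 4 Å molecular sieves, CH2Cl2, rt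
Reagents that add atoms: none
Why: Ley–Griffith oxidation converts only the primary alcohol, the tertiary alcohol being inert to the neutral oxidant.

Step 18
Reactants: 27 2-{(1R,5R)-5-[(1E)-3-hydroxy-3-methylpenta-1,4-dien-1-yl]-4,6,6-trimethylcyclohex-3-en-1-yl}acetaldehyde
Product: 28 (1E)-3-methyl-1-[(1R,5S)-2,6,6-trimethyl-5-(3-methylbut-2-en-1-yl)cyclohex-2-en-1-yl]penta-1,4-dien-3-ol
Conditions: i-PrPPh3I, n-BuLi, THF, 0 °C; then 27, −78 °C → rt
Reagents that add atoms: isopropyltriphenylphosphonium iodide [I-].CC(C)[P+](c1ccccc1)(c1ccccc1)c1ccccc1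
Why: Wittig olefination with the non-stabilised isopropylidene ylide builds the prenyl group (no alkene geometry arises), an excess of ylide accommodating the free tertiary hydroxyl.

Step 19
Reactants: 28 (1E)-3-methyl-1-[(1R,5S)-2,6,6-trimethyl-5-(3-methylbut-2-en-1-yl)cyclohex-2-en-1-yl]penta-1,4-dien-3-ol
Product: 29 {(2E,4E)-3-methyl-5-[(1R,5S)-2,6,6-trimethyl-5-(3-methylbut-2-en-1-yl)cyclohex-2-en-1-yl]penta-2,4-dien-1-yl}triphenylphosphonium bromide
Conditions: PPh3·HBr, MeOH, 0 °C → rt; crystallisation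
Reagents that add atoms: triphenylphosphine hydrobromide [Br-].[PH+](c1ccccc1)(c1ccccc1)c1ccccc1
Why: Same ionisation–phosphine capture as in step 9, the isolated prenyl double bond being expected to survive as isolated trisubstituted alkenes do in related acyclic C15 salts.

Step 20
Reactants: 16 ring B phosphonium bromide; 30 (2E,4E,6E)-2,7-dimethylocta-2,4,6-trienedial
Product: 31 ethyl (2E)-2-methyl-4-{(1R,5S)-4,6,6-trimethyl-5-[(1E,3E,5E,7E,9E,11E)-3,7,12-trimethyl-13-oxotrideca-1,3,5,7,9,11-hexaen-1-yl]cyclohex-3-en-1-yl}but-2-enoate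
Conditions: NaOEt, EtOH–CH2Cl2, 0 °C → rt, 30 (3 equiv), argon, dark
Reagents that add atoms: none
Why: Wittig olefination of the allylic ylide with one formyl group of the symmetrical dialdehyde, used in excess to favour mono-condensation; the new C11′=C12′ bond may form as an E/Z mixture that is equilibrated after step 21.

Step 21
Reactants: 31 C30 aldehyde ester; 29 ring A phosphonium bromide
Product: 32 all-E (2S,6R,2′R,6′S)-2′-[(2E)-4-ethoxy-3-methyl-4-oxobut-2-en-1-yl]-2-(3-methylbut-2-en-1-yl)-ε,ε-carotene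
Conditions: NaOEt, EtOH–CH2Cl2, 0 °C → rt; then n-heptane, reflux, argon, dark
Reagents that add atoms: none
Why: The second Wittig olefination forms C11=C12, and heating the crude polyene should drive the disubstituted Z double bonds to the preferred all-E form without touching the four sp3 stereocentres.

Step 22
Reactants: 32 C50 ethyl ester
Product: 33 all-E (2S,6R,2′R,6′S)-2′-[(2E)-4-hydroxy-3-methylbut-2-en-1-yl]-2-(3-methylbut-2-en-1-yl)-ε,ε-carotene (target)
Conditions: i-Bu2AlH, CH2Cl2, −78 °C; aq. potassium sodium tartrate, argon, dark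
Reagents that add atoms: none
Why: 1,2-Reduction of the isolated α,β-unsaturated ester with i-Bu2AlH gives the primary allylic alcohol with retention of the E geometry, the hydrocarbon polyene being inert.

Compound list
1 | 3-{[tert-butyl(dimethyl)silyl]oxy}propanal | O=CCCO[Si](C)(C)C(C)(C)C | starting material
2 | diethyl (2-oxobutyl)phosphonate | CCC(=O)CP(=O)(OCC)OCC | starting material
3 | (4E)-7-{[tert-butyl(dimethyl)silyl]oxy}hept-4-en-3-one | CCC(=O)/C=C/CCO[Si](C)(C)C(C)(C)C | intermediate (key-step precursor)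
4 | isobutyraldehyde | CC(C)C=O | starting material
5 | (3S)-3-[2-(TBSO)ethyl]-2,2-dimethyl-5-oxoheptanal | CCC(=O)C[C@H](CCO[Si](C)(C)C(C)(C)C)C(C)(C)C=O | intermediate (not isolated)
6 | (5S)-5-[2-(TBSO)ethyl]-2,4,4-trimethylcyclohex-2-en-1-one | O=C1C[C@H](CCO[Si](C)(C)C(C)(C)C)C(C)(C)C=C1C | intermediate (key-step product)
7 | bromomagnesium (3R,5S)-5-[2-(TBSO)ethyl]-3-ethenyl-2,4,4-trimethylcyclohex-1-en-1-olate | C=C[C@H]1C(C)=C(O[Mg]Br)C[C@H](CCO[Si](C)(C)C(C)(C)C)C1(C)C | intermediate (not isolated)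
8 | (3R,5S)-5-[2-(TBSO)ethyl]-3-ethenyl-2,4,4-trimethylcyclohex-1-en-1-yl trifluoromethanesulfonate | C=C[C@H]1C(C)=C(OS(=O)(=O)C(F)(F)F)C[C@H](CCO[Si](C)(C)C(C)(C)C)C1(C)C | intermediate
9 | tert-butyl{2-[(1R,5S)-5-ethenyl-4,6,6-trimethylcyclohex-3-en-1-yl]ethoxy}dimethylsilane (trans) | C=C[C@H]1C(C)=CC[C@H](CCO[Si](C)(C)C(C)(C)C)C1(C)C | intermediate
10 | but-3-en-2-one | CC(=O)C=C | starting material
11 | (3E)-4-{(1S,5R)-5-[2-(TBSO)ethyl]-2,6,6-trimethylcyclohex-2-en-1-yl}but-3-en-2-one | CC(=O)/C=C/[C@H]1C(C)=CC[C@H](CCO[Si](C)(C)C(C)(C)C)C1(C)C | intermediate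
12 | (1E)-1-{(1S,5R)-5-[2-(TBSO)ethyl]-2,6,6-trimethylcyclohex-2-en-1-yl}-3-methylpenta-1,4-dien-3-ol (C3 epimers) | C=CC(C)(O)/C=C/[C@H]1C(C)=CC[C@H](CCO[Si](C)(C)C(C)(C)C)C1(C)C | intermediate
13 | (1E)-1-[(1S,5R)-5-(2-hydroxyethyl)-2,6,6-trimethylcyclohex-2-en-1-yl]-3-methylpenta-1,4-dien-3-ol | C=CC(C)(O)/C=C/[C@H]1C(C)=CC[C@H](CCO)C1(C)C | intermediate
14 | 2-{(1R,5S)-5-[(1E)-3-hydroxy-3-methylpenta-1,4-dien-1-yl]-4,6,6-trimethylcyclohex-3-en-1-yl}acetaldehyde | C=CC(C)(O)/C=C/[C@H]1C(C)=CC[C@H](CC=O)C1(C)C | intermediate (not isolated)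
15 | ethyl (2E)-4-{(1R,5S)-5-[(1E)-3-hydroxy-3-methylpenta-1,4-dien-1-yl]-4,6,6-trimethylcyclohex-3-en-1-yl}-2-methylbut-2-enoate | C=CC(C)(O)/C=C/[C@H]1C(C)=CC[C@H](C/C=C(\C)C(=O)OCC)C1(C)C | intermediate
16 | [(2E,4E)-5-{(1S,5R)-5-[(2E)-4-ethoxy-3-methyl-4-oxobut-2-en-1-yl]-2,6,6-trimethylcyclohex-2-en-1-yl}-3-methylpenta-2,4-dien-1-yl]triphenylphosphonium bromide | [Br-].c1ccccc1[P+](c1ccccc1)(c1ccccc1)C/C=C(\C)/C=C/[C@H]1C(C)=CC[C@H](C/C=C(\C)C(=O)OCC)C1(C)C | intermediate
17 | (1R,5S)-5-[2-(TBSO)ethyl]-2,4,4-trimethylcyclohex-2-en-1-ol (cis) | O[C@@H]1C[C@H](CCO[Si](C)(C)C(C)(C)C)C(C)(C)C=C1C | intermediate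
18 | tributyl(iodomethyl)stannane | CCCC[Sn](CCCC)(CCCC)CI | starting material
19 | tributyl[({(1R,5S)-5-[2-(TBSO)ethyl]-2,4,4-trimethylcyclohex-2-en-1-yl}oxy)methyl]stannane | CCCC[Sn](CCCC)(CCCC)CO[C@@H]1C[C@H](CCO[Si](C)(C)C(C)(C)C)C(C)(C)C=C1C | intermediate
20 | [({(1R,5S)-5-[2-(TBSO)ethyl]-2,4,4-trimethylcyclohex-2-en-1-yl}oxy)methyl]lithium | [Li]CO[C@@H]1C[C@H](CCO[Si](C)(C)C(C)(C)C)C(C)(C)C=C1C | intermediate (not isolated)
21 | {(1R,5R)-5-[2-(TBSO)ethyl]-2,6,6-trimethylcyclohex-2-en-1-yl}methanol (cis) | OC[C@@H]1C(C)=CC[C@H](CCO[Si](C)(C)C(C)(C)C)C1(C)C | intermediate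
22 | (1R,5R)-5-[2-(TBSO)ethyl]-2,6,6-trimethylcyclohex-2-ene-1-carbaldehyde | O=C[C@@H]1C(C)=CC[C@H](CCO[Si](C)(C)C(C)(C)C)C1(C)C | intermediate
23 | diethyl (2-oxopropyl)phosphonate | CC(=O)CP(=O)(OCC)OCC | starting material
24 | (3E)-4-{(1R,5R)-5-[2-(TBSO)ethyl]-2,6,6-trimethylcyclohex-2-en-1-yl}but-3-en-2-one | CC(=O)/C=C/[C@@H]1C(C)=CC[C@H](CCO[Si](C)(C)C(C)(C)C)C1(C)C | intermediate
25 | (1E)-1-{(1R,5R)-5-[2-(TBSO)ethyl]-2,6,6-trimethylcyclohex-2-en-1-yl}-3-methylpenta-1,4-dien-3-ol (C3 epimers) | C=CC(C)(O)/C=C/[C@@H]1C(C)=CC[C@H](CCO[Si](C)(C)C(C)(C)C)C1(C)C | intermediate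
26 | (1E)-1-[(1R,5R)-5-(2-hydroxyethyl)-2,6,6-trimethylcyclohex-2-en-1-yl]-3-methylpenta-1,4-dien-3-ol | C=CC(C)(O)/C=C/[C@@H]1C(C)=CC[C@H](CCO)C1(C)C | intermediate
27 | 2-{(1R,5R)-5-[(1E)-3-hydroxy-3-methylpenta-1,4-dien-1-yl]-4,6,6-trimethylcyclohex-3-en-1-yl}acetaldehyde | C=CC(C)(O)/C=C/[C@@H]1C(C)=CC[C@H](CC=O)C1(C)C | intermediate
28 | (1E)-3-methyl-1-[(1R,5S)-2,6,6-trimethyl-5-(3-methylbut-2-en-1-yl)cyclohex-2-en-1-yl]penta-1,4-dien-3-ol | C=CC(C)(O)/C=C/[C@@H]1C(C)=CC[C@H](CC=C(C)C)C1(C)C | intermediate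
29 | {(2E,4E)-3-methyl-5-[(1R,5S)-2,6,6-trimethyl-5-(3-methylbut-2-en-1-yl)cyclohex-2-en-1-yl]penta-2,4-dien-1-yl}triphenylphosphonium bromide | [Br-].c1ccccc1[P+](c1ccccc1)(c1ccccc1)C/C=C(\C)/C=C/[C@@H]1C(C)=CC[C@H](CC=C(C)C)C1(C)C | intermediate
30 | (2E,4E,6E)-2,7-dimethylocta-2,4,6-trienedial | O=C/C(C)=C/C=C/C=C(C)/C=O | starting material
31 | ethyl (2E)-2-methyl-4-{(1R,5S)-4,6,6-trimethyl-5-[(1E,3E,5E,7E,9E,11E)-3,7,12-trimethyl-13-oxotrideca-1,3,5,7,9,11-hexaen-1-yl]cyclohex-3-en-1-yl}but-2-enoate | O=C/C(C)=C/C=C/C=C(C)/C=C/C=C(C)/C=C/[C@H]1C(C)=CC[C@H](C/C=C(\C)C(=O)OCC)C1(C)C | intermediate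
32 | all-E (2S,6R,2′R,6′S)-2′-[(2E)-4-ethoxy-3-methyl-4-oxobut-2-en-1-yl]-2-(3-methylbut-2-en-1-yl)-ε,ε-carotene | CC(C)=CC[C@H]1CC=C(C)[C@@H](/C=C/C(C)=C/C=C/C(C)=C/C=C/C=C(C)/C=C/C=C(C)/C=C/[C@H]2C(C)=CC[C@H](C/C=C(\C)C(=O)OCC)C2(C)C)C1(C)C | intermediate
33 | all-E (2S,6R,2′R,6′S)-2′-[(2E)-4-hydroxy-3-methylbut-2-en-1-yl]-2-(3-methylbut-2-en-1-yl)-ε,ε-carotene | CC(C)=CC[C@H]1CC=C(C)[C@@H](/C=C/C(C)=C/C=C/C(C)=C/C=C/C=C(C)/C=C/C=C(C)/C=C/[C@H]2C(C)=CC[C@H](C/C=C(\C)CO)C2(C)C)C1(C)C | target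

Total step count: 22. Longest linear sequence: 14 steps (steps 1, 2, 10–19, 21, 22).

Steps most likely to fail

Step 2 (slow Michael addition at the β-substituted iminium ion, insufficient facial discrimination, or diversion of the catalyst by aza-Michael addition). The fallback makes the ring racemic by stoichiometric enamine chemistry and resolves it; it sets out from 3 and 4 and comes back at 17, and at 6 after re-oxidation. Aldehyde 4 and pyrrolidine (K2CO3, removal of water) give 1-(2-methylprop-1-en-1-yl)pyrrolidine F1. F1 and 3 are heated in MeCN, and hydrolysis with aqueous AcOH–NaOAc gives racemic 3-[2-(TBSO)ethyl]-2,2-dimethyl-5-oxoheptanal F2, which KOH in MeOH cyclises to racemic 5-[2-(TBSO)ethyl]-2,4,4-trimethylcyclohex-2-en-1-one F3. NaBH4–CeCl3 reduction gives racemic cis-5-[2-(TBSO)ethyl]-2,4,4-trimethylcyclohex-2-en-1-ol F4. Acylation with vinyl acetate and Candida antarctica lipase B is expected, by the usual size rule for secondary alcohols, to acetylate the (1R) enantiomer to (1R,5S)-5-[2-(TBSO)ethyl]-2,4,4-trimethylcyclohex-2-en-1-yl acetate F5, which is separated from the unreacted (1S,5R) alcohol. K2CO3 in MeOH then returns 17, and MnO2 oxidation of a portion of 17 returns 6 for the ring B branch.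

Step 3 (sluggish conjugate addition at the neopentyl β-carbon with competing 1,2-addition, or incomplete O-triflation of the magnesium enolate). The fallback replaces conjugate addition by a suprafacial [2,3]-shift from the inverted alcohol; it sets out from 17 and comes back at 11. Mitsunobu inversion of 17 (4-nitrobenzoic acid, PPh3, diisopropyl azodicarboxylate) gives (1S,5S)-5-[2-(TBSO)ethyl]-2,4,4-trimethylcyclohex-2-en-1-yl 4-nitrobenzoate F6, and K2CO3 in MeOH gives (1S,5S)-5-[2-(TBSO)ethyl]-2,4,4-trimethylcyclohex-2-en-1-ol F7. KH and 18 give tributyl[({(1S,5S)-5-[2-(TBSO)ethyl]-2,4,4-trimethylcyclohex-2-en-1-yl}oxy)methyl]stannane F8. n-BuLi at −78 °C gives, through [({(1S,5S)-5-[2-(TBSO)ethyl]-2,4,4-trimethylcyclohex-2-en-1-yl}oxy)methyl]lithium F9 (here the C–O bond is pseudo-axial with the arm equatorial, the favourable case), {(1S,5R)-5-[2-(TBSO)ethyl]-2,6,6-trimethylcyclohex-2-en-1-yl}methanol F10. Oxidation with n-Pr4N[RuO4] and N-methylmorpholine N-oxide gives (1S,5R)-5-[2-(TBSO)ethyl]-2,6,6-trimethylcyclohex-2-ene-1-carbaldehyde F11, and olefination with 23 and Ba(OH)2 gives 11.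

Step 12 (competing [1,2]-shift or simple protonation, because the cis ether must rearrange through a conformer in which the axial C2 arm lies syn to the forming bond). The fallback uses an intermolecular anti-selective SN2′ substitution on the inverted ester; it sets out from 17 and comes back at 24. Mitsunobu esterification of 17 with pyridine-2-carboxylic acid (PPh3, diisopropyl azodicarboxylate) gives (1S,5S)-5-[2-(TBSO)ethyl]-2,4,4-trimethylcyclohex-2-en-1-yl pyridine-2-carboxylate F12. CH2=CHMgBr with CuBr·SMe2 in THF at −40 °C should then deliver vinyl to C6 on the face opposite the chelating leaving group, cis to the equatorial arm, giving tert-butyl{2-[(1R,5R)-5-ethenyl-4,6,6-trimethylcyclohex-3-en-1-yl]ethoxy}dimethylsilane F13. Cross-metathesis of F13 with 10 under the conditions of step 5 gives 24.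

Further compounds
F1 | step 2 | 1-(2-methylprop-1-en-1-yl)pyrrolidine | CC(C)=CN1CCCC1
F2 | step 2 | racemic 3-[2-(TBSO)ethyl]-2,2-dimethyl-5-oxoheptanal | CCC(=O)CC(CCO[Si](C)(C)C(C)(C)C)C(C)(C)C=O
F3 | step 2 | racemic 5-[2-(TBSO)ethyl]-2,4,4-trimethylcyclohex-2-en-1-one | O=C1CC(CCO[Si](C)(C)C(C)(C)C)C(C)(C)C=C1C
F4 | step 2 | racemic cis-5-[2-(TBSO)ethyl]-2,4,4-trimethylcyclohex-2-en-1-ol (racemate, one enantiomer drawn) | O[C@@H]1C[C@H](CCO[Si](C)(C)C(C)(C)C)C(C)(C)C=C1C
F5 | step 2 | (1R,5S)-5-[2-(TBSO)ethyl]-2,4,4-trimethylcyclohex-2-en-1-yl acetate | CC(=O)O[C@@H]1C[C@H](CCO[Si](C)(C)C(C)(C)C)C(C)(C)C=C1C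
F6 | step 3 | (1S,5S)-5-[2-(TBSO)ethyl]-2,4,4-trimethylcyclohex-2-en-1-yl 4-nitrobenzoate | O=C(O[C@H]1C[C@H](CCO[Si](C)(C)C(C)(C)C)C(C)(C)C=C1C)c1ccc(cc1)[N+](=O)[O-]
F7 | step 3 | (1S,5S)-5-[2-(TBSO)ethyl]-2,4,4-trimethylcyclohex-2-en-1-ol (trans) | O[C@H]1C[C@H](CCO[Si](C)(C)C(C)(C)C)C(C)(C)C=C1C
F8 | step 3 | tributyl[({(1S,5S)-5-[2-(TBSO)ethyl]-2,4,4-trimethylcyclohex-2-en-1-yl}oxy)methyl]stannane | CCCC[Sn](CCCC)(CCCC)CO[C@H]1C[C@H](CCO[Si](C)(C)C(C)(C)C)C(C)(C)C=C1C
F9 | step 3 | [({(1S,5S)-5-[2-(TBSO)ethyl]-2,4,4-trimethylcyclohex-2-en-1-yl}oxy)methyl]lithium | [Li]CO[C@H]1C[C@H](CCO[Si](C)(C)C(C)(C)C)C(C)(C)C=C1C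
F10 | step 3 | {(1S,5R)-5-[2-(TBSO)ethyl]-2,6,6-trimethylcyclohex-2-en-1-yl}methanol (trans) | OC[C@H]1C(C)=CC[C@H](CCO[Si](C)(C)C(C)(C)C)C1(C)C
F11 | step 3 | (1S,5R)-5-[2-(TBSO)ethyl]-2,6,6-trimethylcyclohex-2-ene-1-carbaldehyde | O=C[C@H]1C(C)=CC[C@H](CCO[Si](C)(C)C(C)(C)C)C1(C)C
F12 | step 12 | (1S,5S)-5-[2-(TBSO)ethyl]-2,4,4-trimethylcyclohex-2-en-1-yl pyridine-2-carboxylate | O=C(O[C@H]1C[C@H](CCO[Si](C)(C)C(C)(C)C)C(C)(C)C=C1C)c1ccccn1
F13 | step 12 | tert-butyl{2-[(1R,5R)-5-ethenyl-4,6,6-trimethylcyclohex-3-en-1-yl]ethoxy}dimethylsilane (cis) | C=C[C@@H]1C(C)=CC[C@H](CCO[Si](C)(C)C(C)(C)C)C1(C)C
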